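A direct plan would brominate 4H-pyran-4-one A1 to 3,5-dibromo-4H-pyran-4-one A2, then magnesiate both remaining ring C–H positions in one flask with TMPMgCl·LiCl: C6–Mg would add to propanal A3 and C2–Mg would take a bromine, giving 2,3,5-tribromo-6-(1-hydroxypropyl)-4H-pyran-4-one A4.
The side chain would then be raised to CBr2 by OH→Br exchange (2,3,5-tribromo-6-(1-bromopropyl)-4H-pyran-4-one A5) and a closing radical bromination at C1′.
Weak point 1, the double ring metalation with aldehyde addition and bromination: a 2-metalated 3-bromo-4-pyranone is set up for β-elimination and ring opening, the amide base can add to the vinylogous ester carbons, and four events must all succeed in one flask.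
Weak point 2, the stepwise climb at C1′ (carbinol, bromide, gem-dibromide): three operations and a throw-away stereocentre for one CBr2, with a substitution at a hindered carbon next to an electron-poor ring.
Weak point 3, the final radical C–H bromination: an electrophilic bromine atom must abstract a hindered, electron-poor C–H alpha to Br, while C2′–H abstraction, HBr loss and attack on the labile C2–Br (a vinylogous acyl bromide) compete on the most advanced intermediate.

**Retrosynthetic overview**
Feature used: in the 4-pyranone ring, C2 carries both O1 and Br and C6 carries the CBr2 carbon C1′; cutting O1–C2 turns C2 into the CBr2= end of a tribromovinyl ketone and C6 into a ketone flanked by an α,α-dibromide.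
Key disconnections: O1–C2 (intramolecular vinylic substitution) and C4–C5 (C-acylation of a methyl ketone), a formal [3+3] union of a tribromoacryloyl unit (C2–C4, from propiolic acid) with a five-carbon ketone (C5, C6, O1, C1′–C3′, from ethyl 2-ethylacetoacetate).
Ring order: the pyranone is the only ring and is closed in the last operation from an acyclic octenedione, so no pyranone is ever functionalised.
Avoidance by design: no ring metalation (the C2 bromine is the one left on the CBr2= terminus), no C1′ carbinol, stereocentre or radical step (C1′ receives both bromines at the outset by bromodecarboxylation through a regiodefined enol); all five C–Br bonds come from polar reactions of Br2.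

Key step: step 4

Remark on the chemistry: the target has no stereocentre; 10 and 11 are drawn as diketones although they should exist largely as enols; 2 would be kept in solution and never taken to dryness.

**Step 1**
Reactants: 1 prop-2-ynoic acid (propiolic acid)
Product: 3 2,3,3-tribromoprop-2-enoic acid, via 3-bromoprop-2-ynoic acid 2 (not isolated)
Conditions: KOH, Br2 (aq. KOBr, 1.1 equiv), H2O, 0 °C; H2SO4, extraction into CH2Cl2; Br2 (1.05 equiv), CH2Cl2, 0 °C → rt
Reagents that add atoms: bromine, BrBr
Why: Hypobromite halogenation of the acidic alkynyl C–H gives the bromoalkyne, and electrophilic addition of Br2 across the triple bond then gives the tribromoalkene, which has no alkene geometry because C3 carries two identical bromines.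

**Step 2**
Reactants: 4 ethyl 2-ethyl-3-oxobutanoate
Product: 8 3,3-dibromopentan-2-one, via sodium 2-ethyl-3-oxobutanoate 5 (not isolated), via sodium 2-bromo-2-ethyl-3-oxobutanoate 6 (not isolated), via 3-bromopent-2-en-2-ol 7 (not isolated)
Conditions: NaOH (1.0 equiv), H2O, rt; CH3CO2H/CH3CO2Na buffer (pH 5), Br2 (2.05 equiv), 0 → 35 °C
Reagents that add atoms: bromine, BrBr
Why: Saponification, enol bromination at C2 and decarboxylation of the α-bromo β-keto acid (bromodecarboxylation) release enol 7 regiospecifically toward C3, where the second Br2 should trap it faster than it ketonises, so both bromines end on one carbon without any enolisation toward the methyl group; the buffer prevents haloform cleavage.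

**Step 3**
Reactants: 3 2,3,3-tribromoprop-2-enoic acid; 8 3,3-dibromopentan-2-one
Product: 10 1,1,2,6,6-pentabromooct-1-ene-3,5-dione, via 2,3,3-tribromoprop-2-enoyl bromide 9 (not isolated)
Conditions: 3, (COBr)2 (1.2 equiv), DMF (2 mol %), CH2Cl2, 0 °C → rt, volatiles off; 8 (1.2 equiv), MgBr2·OEt2 (2.5 equiv), i-Pr2NEt (3.0 equiv, slow addition), CH2Cl2, 0 °C → rt; aq. NaHSO4
Reagents that add atoms: none
Why: Acyl bromide formation followed by crossed Claisen-type C-acylation of the magnesium enolate made by soft enolisation joins the fragments at C4–C5; 8 can enolise only toward its methyl group, the low stationary enolate concentration disfavours loss of bromide, and bromide is the only halide present so any exchange at the vinylic carbons is degenerate.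

**Step 4**
Reactants: 10 1,1,2,6,6-pentabromooct-1-ene-3,5-dione
Product: 13 2,3,5-tribromo-6-(1,1-dibromopropyl)-4H-pyran-4-one, via 1,1,2,4,6,6-hexabromooct-1-ene-3,5-dione 11 (not isolated), via 2,2,3,5-tetrabromo-6-(1,1-dibromopropyl)-2H-pyran-4-ol 12 (not isolated)
Conditions: Br2 (1.0 equiv), CH3CO2Na (2.5 equiv), CH3CO2H, rt; then 50 °C
Reagents that add atoms: bromine, BrBr
Why: Br2 brominates the dione enol at C4, the only enolisable carbon, to give 11 (enol bromination); the enol oxygen on C5, the future O1, then adds to C1, the CBr2= terminus and β-carbon of the tribromovinyl ketone, and adduct 12 expels bromide and a proton (addition–elimination, nucleophilic vinylic substitution) to give the 4-pyranone. The closest known reactions are the closure of ortho-hydroxyaryl β,β-dihalovinyl ketones to 2-halochromones and of 5,5-bis(methylthio)pent-4-ene-1,3-diones to 2-(methylthio)-4-pyranones. The pyranone ring closes in the 6-endo-trig mode through the O1–C2 bond, driven by formation of the cross-conjugated pyranone and loss of HBr to acetate. No stereocentre remains, since C4 of 11 is stereogenic but enolisable and becomes sp2, and C1 carries two identical bromines so that no alkene geometry matters. The step needs attack of the C5 oxygen on C1 instead of attack of the C3 oxygen on C6 (5-exo-tet, leading to a furan-3(2H)-one); this is secured by C6, an ethyl-substituted gem-dibromide and a very poor SN2 centre, by the β,β-dibromoenone being a vinylogous acyl bromide, and by the buffered acidic medium in which the nucleophile is the enol and not the enolate. It also needs a single bromine at C4, secured by 1.0 equiv of Br2 and by convergence of the two orders: material that closes before bromination is the pyranone with C5–H (F4 of the fallback), which the same reagent should brominate at C5 by electrophilic substitution.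

**Compound list**
1 | prop-2-ynoic acid (propiolic acid) | C#CC(=O)O | starting material
2 | 3-bromoprop-2-ynoic acid | OC(=O)C#CBr | intermediate (not isolated)
3 | 2,3,3-tribromoprop-2-enoic acid (tribromoacrylic acid) | OC(=O)C(Br)=C(Br)Br | intermediate
4 | ethyl 2-ethyl-3-oxobutanoate (racemic, configurationally labile) | CCOC(=O)C(CC)C(C)=O | starting material
5 | sodium 2-ethyl-3-oxobutanoate (racemic) | CCC(C(C)=O)C(=O)[O-].[Na+] | intermediate (not isolated)
6 | sodium 2-bromo-2-ethyl-3-oxobutanoate (racemic) | CCC(Br)(C(C)=O)C(=O)[O-].[Na+] | intermediate (not isolated)
7 | 3-bromopent-2-en-2-ol (enol, either geometry) | CCC(Br)=C(C)O | intermediate (not isolated)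
8 | 3,3-dibromopentan-2-one | CCC(Br)(Br)C(C)=O | intermediate
9 | 2,3,3-tribromoprop-2-enoyl bromide | BrC(=O)C(Br)=C(Br)Br | intermediate (not isolated)
10 | 1,1,2,6,6-pentabromooct-1-ene-3,5-dione (drawn as diketone) | CCC(Br)(Br)C(=O)CC(=O)C(Br)=C(Br)Br | intermediate
11 | 1,1,2,4,6,6-hexabromooct-1-ene-3,5-dione (racemic at C4, enolisable) | CCC(Br)(Br)C(=O)C(Br)C(=O)C(Br)=C(Br)Br | intermediate (not isolated)
12 | 2,2,3,5-tetrabromo-6-(1,1-dibromopropyl)-2H-pyran-4-ol | CCC(Br)(Br)C1=C(Br)C(O)=C(Br)C(Br)(Br)O1 | intermediate (not isolated)
13 | 2,3,5-tribromo-6-(1,1-dibromopropyl)-4H-pyran-4-one (achiral) | CCC(Br)(Br)c1oc(Br)c(Br)c(=O)c1Br | target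

**Step count**
Total steps: 4. Longest linear sequence: 3 (steps 1, 3 and 4); step 2 supplies the second fragment.

**Steps most likely to fail**

Step 3. The magnesium enolate of 8 may lose bromide from the neighbouring CBr2 carbon (Favorskii-type pathway) or pass a bromine to a second enolate faster than it is acylated, and O-acylation may compete. The fallback postpones the gem-dibromide until the ring exists. It sets out from acyl bromide 9, made from 3 as above. 9 would be added to the kinetic lithium enolate of commercial pentan-2-one F1 (LiN(i-Pr)2, two equivalents of enolate, THF, −78 °C) to give 1,1,2-tribromooct-1-ene-3,5-dione F2. The conditions of step 4 should turn F2 into 2,3,5-tribromo-6-propyl-4H-pyran-4-one F3. Both C1′ hydrogens of F3 would then be replaced through the vinylogous C1′ lithium enolate (LiN(SiMe3)2, THF, −78 °C, then BrCCl2CCl2Br, run twice in the same flask via the monobromide A5), which comes back to the route at 13. Lateral deprotonation of 2-alkyl-4-pyranones is known, and this endgame involves no radical.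

Step 4. After bromination at C4, the enol oxygen on C3 may displace bromide from C6 to give a furan-3(2H)-one, a second bromine may enter at C4 before the ring closes, or the congested CBr2= terminus may react slowly. The fallback sets out from 10 and closes the ring first under acid (CF3SO3H, catalytic, CH2Cl2, rt to 40 °C, loss of HBr), where no enolate exists and only the conjugate addition–elimination is open, to give 2,3-dibromo-6-(1,1-dibromopropyl)-4H-pyran-4-one F4. C5 of F4 is the β-carbon of the O1–C6=C5 enol ether and the only ring C–H; it would be brominated by electrophilic substitution (Br2, CH3CO2Na, CH3CO2H, 60–80 °C), as is known for the 3,5-dibromination of 4-pyranones, coming back at 13.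

Step 1. Under alkaline hypobromite the bromoalkynoate may decarboxylate or be cleaved, and 2 is unstable when concentrated. The fallback sets out from 1 and avoids any bromoalkyne. Br2 (1 equiv, CH2Cl2, rt) would add to 1 to give (E)-2,3-dibromoprop-2-enoic acid F5. A second addition (neat Br2, visible light, 40 °C) would give 2,2,3,3-tetrabromopropanoic acid F6. Dehydrobromination (KOH, 2 equiv, EtOH, 0 °C; then H2SO4) would come back to the route at 3; it would be kept cold so that decarboxylative loss of bromide does not compete.

**Further compounds**
F1 | step 3 | pentan-2-one (commercial) | CCCC(C)=O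
F2 | step 3 | 1,1,2-tribromooct-1-ene-3,5-dione | CCCC(=O)CC(=O)C(Br)=C(Br)Br
F3 | step 3 | 2,3,5-tribromo-6-propyl-4H-pyran-4-one | CCCc1oc(Br)c(Br)c(=O)c1Br
F4 | step 4 | 2,3-dibromo-6-(1,1-dibromopropyl)-4H-pyran-4-one | CCC(Br)(Br)c1cc(=O)c(Br)c(Br)o1
F5 | step 1 | (E)-2,3-dibromoprop-2-enoic acid | Br/C=C(/Br)C(=O)O
F6 | step 1 | 2,2,3,3-tetrabromopropanoic acid | OC(=O)C(Br)(Br)C(Br)Br
A1 | direct plan | 4H-pyran-4-one | O=c1ccocc1
A2 | direct plan | 3,5-dibromo-4H-pyran-4-one | O=c1c(Br)cocc1Br
A3 | direct plan | propanal | CCC=O
A4 | direct plan | 2,3,5-tribromo-6-(1-hydroxypropyl)-4H-pyran-4-one (racemic) | CCC(O)c1oc(Br)c(Br)c(=O)c1Br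
A5 | direct plan | 2,3,5-tribromo-6-(1-bromopropyl)-4H-pyran-4-one (racemic) | CCC(Br)c1oc(Br)c(Br)c(=O)c1Br
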